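**Plan**

- Retrosynthesis: ring C is opened at O1–C2 and C2–C3 by removing the one-carbon unit C2, which leaves a protected deoxybenzoin. This is cut at the C4–C4a aryl–carbonyl bond into a ring A aryllithium and a ring B arylacetic Weinreb amide. The two ring A–CH2 bonds at C6 and C8 are cut back to two O-(1,1-dimethylallyl) ethers of phloroglucinol.
- Forward order: phloroglucinol diether, then a double Claisen rearrangement (both prenyl C–C bonds, no ring), tris-MOM ether, lithiation of the last ring carbon and acylation (fragments joined), enaminone, and finally acid to close ring C and free the phenols.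
- Enabling feature: ring A is a phloroglucinol (oxygens on C5, C7 and C8a) with linear prenyl groups on C6 and C8. The three ring carbons of free phloroglucinol are equivalent, so prenyl groups on any two of them give one compound, and the third carbon (C4a) remains for the acyl group.
- Stereochemistry: the target has no stereocentre and no stereogenic double bond, so nothing has to be controlled.

Key step: step 3

Assumption: the alkene geometry of formamide 11 is left undefined and enaminone 20 is drawn E, since neither geometry affects the outcome. Adduct 18 is racemic. In step 11, ring closure is taken to precede loss of the remaining MOM groups (intermediate 21); the reverse order would give the same product.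

**Route**

Step 1
Reactants: 1 phloroglucinol (anhydrous); 2 3-chloro-3-methylbut-1-yne
Product: 3 3,5-bis(2-methylbut-3-yn-2-yloxy)phenol
Conditions: 2 (2.2 equiv), DBU (2.6 equiv), CuCl2·2H2O (1 mol%), MeCN, −5 to 0 °C
Reagents that add atoms: none
Why: Copper-catalysed propargylic etherification (copper acetylide/allenylidene pathway) should alkylate the phenoxide at oxygen with the tertiary carbon only, and with about two equivalents the diether should be the main member of a statistical set from which the mono-ether can be resubmitted.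

Step 2
Reactants: 3 3,5-bis(2-methylbut-3-yn-2-yloxy)phenol
Product: 4 3,5-bis(2-methylbut-3-en-2-yloxy)phenol
Conditions: H2 (1 atm), Pd/CaCO3 poisoned with Pb(OAc)2 (5 wt% Pd), quinoline, EtOAc, 20 °C
Reagents that add atoms: none
Why: Lindlar-type semihydrogenation of the terminal alkynes should stop at the alkenes on the lead- and quinoline-poisoned surface, and running it at ambient temperature keeps the labile tertiary allyl ethers from rearranging early.

Step 3
Reactants: 4 3,5-bis(2-methylbut-3-en-2-yloxy)phenol
Product: 7 2,4-bis(3-methylbut-2-en-1-yl)benzene-1,3,5-triol, via 2-prenyl mono-ether 5 (not isolated), via 4-prenyl mono-ether 6 (not isolated)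
Conditions: degassed PhMe, 110 °C, Ar
Reagents that add atoms: none
Why: Each tertiary allyl aryl ether should undergo a concerted suprafacial [3,3] sigmatropic shift through a chair-like six-membered transition state to an ortho-dienone that enolises to the phenol, and the allylic transposition of this aromatic Claisen rearrangement turns the O-bound 1,1-dimethylallyl group into a C-bound linear prenyl group. The closest known reaction type is the thermal rearrangement of aryl 1,1-dimethylallyl ethers to ortho-prenylphenols, which electron-rich meta-oxygenated arenes undergo at moderate temperature. No ring closes and no stereocentre is created, so neither a mode of closure nor a stereocontrol element applies. The step needs positional and linear-over-branched selectivity: the second is fixed by the pericyclic mechanism under neutral conditions, and the first is made irrelevant by the threefold symmetry of the phloroglucinol core, because both oxygens end as free hydroxyls and prenyl groups on any two different ring carbons (the paths through 5 and through 6) describe the same triol 7. The only outcome to avoid is a second shift onto the carbon that already bears a prenyl group; that terminus is the more hindered one and its dienone cannot aromatise and can return by retro-[3,3] shift, whereas migration to a free carbon is made irreversible by enolisation. Degassed, acid-free solvent should keep the ortho-prenylphenols from closing to chromans and the triol from oxidising.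

Step 4
Reactants: 7 2,4-bis(3-methylbut-2-en-1-yl)benzene-1,3,5-triol
Product: 8 1,3,5-tris(methoxymethoxy)-2,4-bis(3-methylbut-2-en-1-yl)benzene
Conditions: MOMCl (4.5 equiv), i-Pr2NEt (6 equiv), CH2Cl2, 0 to 40 °C
Reagents that add atoms: chloromethyl methyl ether (MOMCl), COCCl
Why: O-alkylation of the phenols with the hard oxocarbenium-type electrophile MOMCl (acetal protection) should cap all three oxygens without touching the alkenes and installs the groups that later direct the lithiation.

Step 5
Reactants: 9 4-hydroxy-2-methoxybenzaldehyde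
Product: 10 2-methoxy-4-(methoxymethoxy)benzaldehyde
Conditions: MOMCl, i-Pr2NEt, CH2Cl2, 0 °C to rt
Reagents that add atoms: chloromethyl methyl ether (MOMCl), COCCl
Why: MOM protection of the single phenol under amine base is routine, leaves the aldehyde untouched and gives a group stable to all the basic steps that follow.

Step 6
Reactants: 10 2-methoxy-4-(methoxymethoxy)benzaldehyde
Product: 12 2-[2-methoxy-4-(methoxymethoxy)phenyl]acetonitrile, via tosylvinyl formamide 11 (not isolated)
Conditions: TosMIC, t-BuOK, DME, −40 °C; then MeOH, 65 °C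
Reagents that add atoms: p-toluenesulfonylmethyl isocyanide (TosMIC), Cc1ccc(cc1)S(=O)(=O)C[N+]#[C-]
Why: In the van Leusen reductive cyanation the TosMIC anion adds to the aldehyde, the oxazoline opens to formamide 11, and methanolysis of the formyl group followed by loss of sulfinate should give the nitrile one carbon longer.

Step 7
Reactants: 12 2-[2-methoxy-4-(methoxymethoxy)phenyl]acetonitrile
Product: 14 2-[2-methoxy-4-(methoxymethoxy)phenyl]acetic acid, via potassium carboxylate 13 (not isolated)
Conditions: KOH, EtOH/H2O, 85 °C; then 1 M HCl to pH 4, 0 °C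
Reagents that add atoms: potassium hydroxide, [K+].[OH-]; water, O
Why: Alkaline nitrile hydrolysis leaves the aryl MOM ether and methyl ether intact, and a brief cold acidification to pH 4 should free the acid without cleaving the acetal.

Step 8
Reactants: 14 2-[2-methoxy-4-(methoxymethoxy)phenyl]acetic acid
Product: 16 N-methoxy-2-[2-methoxy-4-(methoxymethoxy)phenyl]-N-methylacetamide, via acyl imidazole 15 (not isolated)
Conditions: CDI, CH2Cl2, rt; then MeNH(OMe)·HCl, rt
Reagents that add atoms: N,O-dimethylhydroxylamine hydrochloride, CNOC.Cl; 1,1'-carbonyldiimidazole (CDI), O=C(n1ccnc1)n1ccnc1 (imidazolyl group of intermediate 15 only)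
Why: Amide coupling through the acyl imidazole is a standard, nearly neutral way to a Weinreb amide and should not disturb the MOM ether.

Step 9
Reactants: 8 1,3,5-tris(methoxymethoxy)-2,4-bis(3-methylbut-2-en-1-yl)benzene; 16 N-methoxy-2-[2-methoxy-4-(methoxymethoxy)phenyl]-N-methylacetamide
Product: 19 2-[2-methoxy-4-(methoxymethoxy)phenyl]-1-[2,4,6-tris(methoxymethoxy)-3,5-bis(3-methylbut-2-en-1-yl)phenyl]ethan-1-one, via aryllithium 17 (not isolated), via tetrahedral lithium adduct 18 (not isolated)
Conditions: n-BuLi (1.05 equiv), THF, 0 °C, 1 h; then 16 (1.1 equiv), −78 to 0 °C; then H2O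
Reagents that add atoms: n-butyllithium, [Li]CCCC (lithium of intermediates 17 and 18 only)
Why: Directed ortho-metalation should remove the only ring hydrogen of 8, which lies between two lithium-chelating MOM ethers, and aryllithium 17 should add once to the amide because chelate 18 holds the tetrahedral stage until the aqueous quench (Weinreb ketone synthesis), with the low addition temperature chosen to limit α-deprotonation of the amide.

Step 10
Reactants: 19 2-[2-methoxy-4-(methoxymethoxy)phenyl]-1-[2,4,6-tris(methoxymethoxy)-3,5-bis(3-methylbut-2-en-1-yl)phenyl]ethan-1-one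
Product: 20 (E)-3-(dimethylamino)-2-[2-methoxy-4-(methoxymethoxy)phenyl]-1-[2,4,6-tris(methoxymethoxy)-3,5-bis(3-methylbut-2-en-1-yl)phenyl]prop-2-en-1-one
Conditions: Me2NCH(OMe)2, PhMe, 100 °C
Reagents that add atoms: N,N-dimethylformamide dimethyl acetal, COC(OC)N(C)C
Why: Condensation of the doubly activated methylene with the formamide acetal (enaminone formation) supplies the C2 carbon under neutral conditions, and because every phenol is masked the reagent cannot O-methylate.

Step 11
Reactants: 20 (E)-3-(dimethylamino)-2-[2-methoxy-4-(methoxymethoxy)phenyl]-1-[2,4,6-tris(methoxymethoxy)-3,5-bis(3-methylbut-2-en-1-yl)phenyl]prop-2-en-1-one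
Product: 22 5,7-dihydroxy-3-(4-hydroxy-2-methoxyphenyl)-6,8-bis(3-methylbut-2-en-1-yl)-4H-chromen-4-one, via tris-MOM isoflavone 21 (not isolated)
Conditions: 3 M aq. HCl, MeOH/THF, 45 °C
Reagents that add atoms: none
Why: Acid-catalysed MOM acetal cleavage should free one of the two symmetry-equivalent phenols ortho to the ketone, which adds to the β-carbon of the protonated enaminone and expels dimethylamine (addition–elimination closure of the chromone ring, the enaminone route to isoflavones), while the remaining MOM ethers hydrolyse under the same dilute conditions, kept mild because the ortho-prenylphenols would otherwise risk hydration or chroman formation.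

**Compound list**

1 | phloroglucinol (benzene-1,3,5-triol) | Oc1cc(O)cc(O)c1 | starting material
2 | 3-chloro-3-methylbut-1-yne | CC(C)(Cl)C#C | starting material
3 | 3,5-bis(2-methylbut-3-yn-2-yloxy)phenol | Oc1cc(OC(C)(C)C#C)cc(OC(C)(C)C#C)c1 | intermediate
4 | 3,5-bis(2-methylbut-3-en-2-yloxy)phenol | Oc1cc(OC(C)(C)C=C)cc(OC(C)(C)C=C)c1 | intermediate
5 | 5-(2-methylbut-3-en-2-yloxy)-2-(3-methylbut-2-en-1-yl)benzene-1,3-diol | Oc1cc(OC(C)(C)C=C)cc(O)c1CC=C(C)C | intermediate (not isolated)
6 | 5-(2-methylbut-3-en-2-yloxy)-4-(3-methylbut-2-en-1-yl)benzene-1,3-diol | Oc1cc(O)c(CC=C(C)C)c(OC(C)(C)C=C)c1 | intermediate (not isolated)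
7 | 2,4-bis(3-methylbut-2-en-1-yl)benzene-1,3,5-triol (2,4-diprenylphloroglucinol) | Oc1cc(O)c(CC=C(C)C)c(O)c1CC=C(C)C | intermediate
8 | 1,3,5-tris(methoxymethoxy)-2,4-bis(3-methylbut-2-en-1-yl)benzene | COCOc1cc(OCOC)c(CC=C(C)C)c(OCOC)c1CC=C(C)C | intermediate
9 | 4-hydroxy-2-methoxybenzaldehyde | COc1cc(O)ccc1C=O | starting material
10 | 2-methoxy-4-(methoxymethoxy)benzaldehyde | COCOc1ccc(C=O)c(OC)c1 | intermediate
11 | N-{2-[2-methoxy-4-(methoxymethoxy)phenyl]-1-(4-methylbenzenesulfonyl)ethenyl}formamide (alkene geometry not defined) | COCOc1ccc(C=C(NC=O)S(=O)(=O)c2ccc(C)cc2)c(OC)c1 | intermediate (not isolated)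
12 | 2-[2-methoxy-4-(methoxymethoxy)phenyl]acetonitrile | COCOc1ccc(CC#N)c(OC)c1 | intermediate
13 | potassium 2-[2-methoxy-4-(methoxymethoxy)phenyl]acetate | COCOc1ccc(CC(=O)[O-])c(OC)c1.[K+] | intermediate (not isolated)
14 | 2-[2-methoxy-4-(methoxymethoxy)phenyl]acetic acid | COCOc1ccc(CC(=O)O)c(OC)c1 | intermediate
15 | 1-(imidazol-1-yl)-2-[2-methoxy-4-(methoxymethoxy)phenyl]ethan-1-one | COCOc1ccc(CC(=O)n2ccnc2)c(OC)c1 | intermediate (not isolated)
16 | N-methoxy-2-[2-methoxy-4-(methoxymethoxy)phenyl]-N-methylacetamide | COCOc1ccc(CC(=O)N(C)OC)c(OC)c1 | intermediate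
17 | [2,4,6-tris(methoxymethoxy)-3,5-bis(3-methylbut-2-en-1-yl)phenyl]lithium | [Li]c1c(OCOC)c(CC=C(C)C)c(OCOC)c(CC=C(C)C)c1OCOC | intermediate (not isolated)
18 | lithium 1-[methoxy(methyl)amino]-2-[2-methoxy-4-(methoxymethoxy)phenyl]-1-[2,4,6-tris(methoxymethoxy)-3,5-bis(3-methylbut-2-en-1-yl)phenyl]ethan-1-olate (racemic) | [Li]OC(Cc1ccc(OCOC)cc1OC)(N(C)OC)c1c(OCOC)c(CC=C(C)C)c(OCOC)c(CC=C(C)C)c1OCOC | intermediate (not isolated)
19 | 2-[2-methoxy-4-(methoxymethoxy)phenyl]-1-[2,4,6-tris(methoxymethoxy)-3,5-bis(3-methylbut-2-en-1-yl)phenyl]ethan-1-one | COCOc1ccc(CC(=O)c2c(OCOC)c(CC=C(C)C)c(OCOC)c(CC=C(C)C)c2OCOC)c(OC)c1 | intermediate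
20 | (E)-3-(dimethylamino)-2-[2-methoxy-4-(methoxymethoxy)phenyl]-1-[2,4,6-tris(methoxymethoxy)-3,5-bis(3-methylbut-2-en-1-yl)phenyl]prop-2-en-1-one | CN(C)/C=C(/C(=O)c1c(OCOC)c(CC=C(C)C)c(OCOC)c(CC=C(C)C)c1OCOC)c1ccc(OCOC)cc1OC | intermediate
21 | 5,7-bis(methoxymethoxy)-3-[2-methoxy-4-(methoxymethoxy)phenyl]-6,8-bis(3-methylbut-2-en-1-yl)-4H-chromen-4-one | COCOc1ccc(-c2coc3c(CC=C(C)C)c(OCOC)c(CC=C(C)C)c(OCOC)c3c2=O)c(OC)c1 | intermediate (not isolated)
22 | 5,7-dihydroxy-3-(4-hydroxy-2-methoxyphenyl)-6,8-bis(3-methylbut-2-en-1-yl)-4H-chromen-4-one | COc1cc(O)ccc1-c1coc2c(CC=C(C)C)c(O)c(CC=C(C)C)c(O)c2c1=O | target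

**Step count**

Total: 11 steps. Longest linear sequence: 7 steps (steps 1–4 and 9–11 from phloroglucinol; equally steps 5–11 from the aldehyde).

**Steps most likely to fail**

Step 9. The hindered, doubly chelated aryllithium 17 may act as a base and remove a benzylic α-proton of amide 16 (enolisation instead of addition), or lithiation may stray to a benzylic-allylic CH2 of a prenyl group. The fallback sets out from 8 and makes the aryl–carbonyl bond with a less acidic partner, then the CH2–aryl bond by cross-coupling. Lithiation as before gives 17, which is trapped with N-methoxy-N-methylacetamide; this should pass through the racemic lithium hemiaminal adduct F1 and give, after aqueous quench, 1-[2,4,6-tris(methoxymethoxy)-3,5-bis(3-methylbut-2-en-1-yl)phenyl]ethan-1-one F2. Ring B then enters as an electrophile: commercial 4-bromo-3-methoxyphenol F3 is converted with MOMCl and i-Pr2NEt into 1-bromo-2-methoxy-4-(methoxymethoxy)benzene F4. A palladium-catalysed ketone α-arylation of F2 with F4 (Pd2(dba)3, XPhos, NaOt-Bu, toluene, 80 °C; zerovalent palladium inserts into the C–Br bond and couples with the sodium enolate) comes back to the route at deoxybenzoin 19.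

Step 3. The tertiary ethers may lose isoprene thermally before they rearrange, the second shift may land on the ring carbon that already carries a prenyl group (dearomatised geminal dialkylation), an ortho-prenylphenol may close onto its double bond, or the triol may oxidise in air. The fallback sets out from 1 and forms the two C-prenyl bonds by iterative directed ortho-metalation. Compound 1 is protected (MOMCl, i-Pr2NEt, CH2Cl2) as 1,3,5-tris(methoxymethoxy)benzene F5. Treatment with n-BuLi in THF at 0 °C gives [2,4,6-tris(methoxymethoxy)phenyl]lithium F6, which with CuI (10 mol%) and 1-bromo-3-methylbut-2-ene should give 1,3,5-tris(methoxymethoxy)-2-(3-methylbut-2-en-1-yl)benzene F7. A second round of the same operations, through [2,4,6-tris(methoxymethoxy)-3-(3-methylbut-2-en-1-yl)phenyl]lithium F8, comes back to the route at 8.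

Step 1. The three equivalent hydroxyls react at similar rates, so under- and over-alkylation erode the yield of the diether, and the very electron-rich ring may also be alkylated at carbon. The fallback sets out from chloride 2 and uses commercial 1-(3,5-dihydroxyphenyl)ethan-1-one F9 in place of 1. With only two hydroxyls, exhaustive etherification under the same CuCl2·2H2O/DBU conditions should give 1-[3,5-bis(2-methylbut-3-yn-2-yloxy)phenyl]ethan-1-one F10. Baeyer–Villiger oxidation (mCPBA, NaHCO3, CH2Cl2) with aryl migration should give 3,5-bis(2-methylbut-3-yn-2-yloxy)phenyl acetate F11, and methanolysis (K2CO3 cat., MeOH, 0 °C) comes back to the route at 3.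

**Further compounds**

F1 | step 9 | lithium 1-[methoxy(methyl)amino]-1-[2,4,6-tris(methoxymethoxy)-3,5-bis(3-methylbut-2-en-1-yl)phenyl]ethan-1-olate (racemic) | [Li]OC(C)(N(C)OC)c1c(OCOC)c(CC=C(C)C)c(OCOC)c(CC=C(C)C)c1OCOC
F2 | step 9 | 1-[2,4,6-tris(methoxymethoxy)-3,5-bis(3-methylbut-2-en-1-yl)phenyl]ethan-1-one | CC(=O)c1c(OCOC)c(CC=C(C)C)c(OCOC)c(CC=C(C)C)c1OCOC
F3 | step 9 | 4-bromo-3-methoxyphenol | COc1cc(O)ccc1Br
F4 | step 9 | 1-bromo-2-methoxy-4-(methoxymethoxy)benzene | COCOc1ccc(Br)c(OC)c1
F5 | step 3 | 1,3,5-tris(methoxymethoxy)benzene | COCOc1cc(OCOC)cc(OCOC)c1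
F6 | step 3 | [2,4,6-tris(methoxymethoxy)phenyl]lithium | [Li]c1c(OCOC)cc(OCOC)cc1OCOC
F7 | step 3 | 1,3,5-tris(methoxymethoxy)-2-(3-methylbut-2-en-1-yl)benzene | COCOc1cc(OCOC)c(CC=C(C)C)c(OCOC)c1
F8 | step 3 | [2,4,6-tris(methoxymethoxy)-3-(3-methylbut-2-en-1-yl)phenyl]lithium | [Li]c1c(OCOC)cc(OCOC)c(CC=C(C)C)c1OCOC
F9 | step 1 | 1-(3,5-dihydroxyphenyl)ethan-1-one | CC(=O)c1cc(O)cc(O)c1
F10 | step 1 | 1-[3,5-bis(2-methylbut-3-yn-2-yloxy)phenyl]ethan-1-one | CC(=O)c1cc(OC(C)(C)C#C)cc(OC(C)(C)C#C)c1
F11 | step 1 | 3,5-bis(2-methylbut-3-yn-2-yloxy)phenyl acetate | CC(=O)Oc1cc(OC(C)(C)C#C)cc(OC(C)(C)C#C)c1
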